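**Assumption:** the target (6-MeO-BDE-47, 1,5-dibromo-2-(2,4-dibromophenoxy)-3-methoxybenzene) has no stereocentre and no hindered axis, so it is achiral and "single enantiomer" needs no stereocontrol.

**Retrosynthetic overview**
- The only strategic disconnection is the diaryl ether C–O bond: 2,4-dibromo-6-methoxyphenol plus a 2,4-dibromophenyl cation equivalent, here an aryl(2,4,6-trimethoxyphenyl)iodonium salt.
- The phenol comes from 2-bromo-6-methoxyphenol by bromination para to OH. Both ring-A bromines sit ortho/para to the ether oxygen and meta to OMe, so they must be installed at the free-phenol stage.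
- The iodonium salt comes in one pot from 2,4-dibromo-1-iodobenzene and 1,3,5-trimethoxybenzene.
- No ring is formed; both benzene rings are purchased. The route is convergent, 2 + 1 steps.

**Route**

Step 1
Reactants: 1 2-bromo-6-methoxyphenol
Product: 2 2,4-dibromo-6-methoxyphenol
Conditions: NBS (1.0 equiv), MeCN, 0 °C to rt
Reagents that add atoms: N-bromosuccinimide, O=C1CCC(=O)N1Br
Why: Electrophilic aromatic bromination directed by the free OH, the strongest activator, goes to the only open ortho/para site (C4, para to OH), since both ortho positions carry Br and OMe.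

Step 2
Reactants: 3 2,4-dibromo-1-iodobenzene; 4 1,3,5-trimethoxybenzene
Product: 6 (2,4-dibromophenyl)(2,4,6-trimethoxyphenyl)iodonium tosylate, via hydroxy(tosyloxy)iodoarene 5 (not isolated)
Conditions: mCPBA, TsOH·H2O, MeCN, 77 °C; then 4, 77 °C; Et2O precipitation
Reagents that add atoms: p-toluenesulfonic acid monohydrate, Cc1ccc(cc1)S(=O)(=O)O.O
Why: One-pot oxidation of the aryl iodide to a Koser-type iodine(III) species, followed by electrophilic aromatic substitution (SEAr) on the very electron-rich trimethoxybenzene, gives the unsymmetrical diaryliodonium salt.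

Step 3
Reactants: 2 2,4-dibromo-6-methoxyphenol; 6 (2,4-dibromophenyl)(2,4,6-trimethoxyphenyl)iodonium tosylate
Product: 8 1,5-dibromo-2-(2,4-dibromophenoxy)-3-methoxybenzene (target), via potassium 2,4-dibromo-6-methoxyphenoxide 7 (not isolated)
Conditions: t-BuOK (1.0 equiv), THF, 0 °C; then 6 (1.2 equiv), 40 °C
Reagents that add atoms: none
Why: Metal-free O-arylation with a diaryliodonium salt (ligand exchange on iodine(III), then ligand coupling) transfers the electron-poor, ortho-substituted 2,4-dibromophenyl group while the trimethoxyphenyl dummy leaves as its iodide; the pre-formed weakly basic phenoxide avoids aryne pathways and no stereocentre is involved.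

**Compound list**
1 | 2-bromo-6-methoxyphenol | COc1cccc(Br)c1O | starting material
2 | 2,4-dibromo-6-methoxyphenol | COc1cc(Br)cc(Br)c1O | intermediate
3 | 2,4-dibromo-1-iodobenzene | Ic1ccc(Br)cc1Br | starting material
4 | 1,3,5-trimethoxybenzene | COc1cc(OC)cc(OC)c1 | starting material
5 | 2,4-dibromo-1-[hydroxy(tosyloxy)-λ3-iodanyl]benzene | Cc1ccc(cc1)S(=O)(=O)OI(O)c1ccc(Br)cc1Br | intermediate
6 | (2,4-dibromophenyl)(2,4,6-trimethoxyphenyl)iodonium tosylate | COc1cc(OC)c([I+]c2ccc(Br)cc2Br)c(OC)c1.Cc1ccc(cc1)S(=O)(=O)[O-] | intermediate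
7 | potassium 2,4-dibromo-6-methoxyphenoxide | COc1cc(Br)cc(Br)c1[O-].[K+] | intermediate
8 | 1,5-dibromo-2-(2,4-dibromophenoxy)-3-methoxybenzene | COc1cc(Br)cc(Br)c1Oc1ccc(Br)cc1Br | target

**Total step count:** 3
**Longest linear sequence:** 2 steps (1 → 2 → 8, or 3 → 6 → 8)

**Steps most likely to fail, with fallbacks**

Step 3 (most at risk: a di-ortho-substituted, electron-poor phenoxide must attack an ortho-substituted aryl on iodine). The fallback sets out from compound 2 and returns at compound 8, replacing the iodonium coupling by SNAr followed by a Sandmeyer reaction. Phenol 2 is heated with 4-bromo-1-fluoro-2-nitrobenzene (Fc1ccc(Br)cc1[N+](=O)[O-]) and K2CO3 in DMF at 80 °C to give 1,5-dibromo-2-(4-bromo-2-nitrophenoxy)-3-methoxybenzene F1. The nitro group is reduced with Fe/NH4Cl in EtOH/H2O at 70 °C, which leaves the aryl bromides intact, to give 5-bromo-2-(2,4-dibromo-6-methoxyphenoxy)aniline F2. Diazotisation with NaNO2 in 48% HBr at 0 °C gives 5-bromo-2-(2,4-dibromo-6-methoxyphenoxy)benzenediazonium bromide F3, which is not isolated and is warmed with CuBr/HBr to 60 °C to give 8.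

Step 2 (the trimethoxybenzene can be oxidised instead of arylated, or the salt may fail to crystallise). The fallback sets out from compound 3 and returns at compound 8, using a symmetrical salt made by boron–iodine exchange so that no dummy aryl and no chemoselectivity question remain. Compound 3 is oxidised with mCPBA and BF3·OEt2 in CH2Cl2 at rt, then (2,4-dibromophenyl)boronic acid (OB(O)c1ccc(Br)cc1Br) is added at 0 °C to rt to give bis(2,4-dibromophenyl)iodonium tetrafluoroborate F4. F4 is used in place of 6 with phenoxide 7 under the step 3 conditions to give 8; the released aryl iodide 3 can be recycled.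

Step 1 (possible over-bromination, or some attack para to OMe). The fallback sets out from compound 6 and returns at compound 8, taking the ring-A bromine pattern from a purchased compound and introducing the oxygen later. Commercial 3,5-dibromo-2-hydroxybenzaldehyde (O=Cc1cc(Br)cc(Br)c1O) is O-arylated with 6 (t-BuOK, THF, 40–60 °C) to give 3,5-dibromo-2-(2,4-dibromophenoxy)benzaldehyde F5. Baeyer–Villiger oxidation (mCPBA, CH2Cl2, rt), with aryl migration helped by the ortho aryloxy group, gives 3,5-dibromo-2-(2,4-dibromophenoxy)phenyl formate F6. Methanolysis (K2CO3, MeOH, rt) gives 3,5-dibromo-2-(2,4-dibromophenoxy)phenol F7, and O-methylation (MeI, K2CO3, acetone, reflux) gives 8.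

**Further compounds**
F1 | step 3 | 1,5-dibromo-2-(4-bromo-2-nitrophenoxy)-3-methoxybenzene | COc1cc(Br)cc(Br)c1Oc1ccc(Br)cc1[N+](=O)[O-]
F2 | step 3 | 5-bromo-2-(2,4-dibromo-6-methoxyphenoxy)aniline | COc1cc(Br)cc(Br)c1Oc1ccc(Br)cc1N
F3 | step 3 | 5-bromo-2-(2,4-dibromo-6-methoxyphenoxy)benzenediazonium bromide | COc1cc(Br)cc(Br)c1Oc1ccc(Br)cc1[N+]#N.[Br-]
F4 | step 2 | bis(2,4-dibromophenyl)iodonium tetrafluoroborate | Brc1ccc([I+]c2ccc(Br)cc2Br)c(Br)c1.F[B-](F)(F)F
F5 | step 1 | 3,5-dibromo-2-(2,4-dibromophenoxy)benzaldehyde | O=Cc1cc(Br)cc(Br)c1Oc1ccc(Br)cc1Br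
F6 | step 1 | 3,5-dibromo-2-(2,4-dibromophenoxy)phenyl formate | O=COc1cc(Br)cc(Br)c1Oc1ccc(Br)cc1Br
F7 | step 1 | 3,5-dibromo-2-(2,4-dibromophenoxy)phenol | Oc1cc(Br)cc(Br)c1Oc1ccc(Br)cc1Br
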